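**Strategy.** The target is cut at the bond between the bridging methylene carbon and C8 of ring A of (+)-catechin. Because that CH2 sits between two phenolic OH groups of the fully substituted acylphloroglucinol ring, it is a latent ortho-quinone methide, and C8 of the flavan (ortho to 7-OH and to the pyran oxygen) is a phloroglucinol-type nucleophile. In one operation the acylphloroglucinol, a one-carbon iminium salt and unprotected (+)-catechin are joined: aminomethylation, loss of dimethylamine and Friedel–Crafts capture of the quinone methide. Both stereocentres are bought with catechin. The precursor of the key step is simply the free acylphloroglucinol with a single open nuclear position.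

Key step: step 5

Remark: 1, 2, 7 and 8 are taken as commercial. The (2R,3S) centres of the target are those of natural (+)-catechin, so no stereocentre has to be made and none is touched.

**Step 1**
Reactants: 1 2,4,6-trihydroxytoluene; 2 isobutyryl chloride
Product: 3 1-(2,4,6-trihydroxy-3-methylphenyl)-2-methylpropan-1-one
Conditions: AlCl3 (3 equiv), PhNO2–CH2Cl2, 0 to 60 °C; then aq. HCl
Reagents that add atoms: none
Why: Friedel–Crafts acylation of the phloroglucinol nucleus; the two free positions of 1 are equivalent by symmetry and the first acyl group deactivates the ring towards a second acylation, so a single mono-ketone should form.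

**Step 2**
Reactants: 3 1-(2,4,6-trihydroxy-3-methylphenyl)-2-methylpropan-1-one
Product: 4 1-[2-hydroxy-4,6-bis(methoxymethoxy)-3-methylphenyl]-2-methylpropan-1-one
Conditions: MOMCl (2.1 equiv), K2CO3, acetone, 0 °C to rt
Reagents that add atoms: chloromethyl methyl ether, COCCl
Why: Williamson-type O-alkylation (MOM ether formation), in which the unchelated 4-OH should react first and then the 6-OH next to the free C5–H, while the 2-OH, flanked by the C-methyl and the acyl group and chelated to the carbonyl, should stay free.

**Step 3**
Reactants: 4 1-[2-hydroxy-4,6-bis(methoxymethoxy)-3-methylphenyl]-2-methylpropan-1-one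
Product: 5 1-[2-methoxy-4,6-bis(methoxymethoxy)-3-methylphenyl]-2-methylpropan-1-one
Conditions: MeI (3 equiv), K2CO3, DMF, 50 °C
Reagents that add atoms: iodomethane, CI
Why: Williamson ether synthesis on the last, chelated phenol with a small electrophile under non-enolising carbonate conditions, which fixes the methoxy group between the C-methyl and the acyl group.

**Step 4**
Reactants: 5 1-[2-methoxy-4,6-bis(methoxymethoxy)-3-methylphenyl]-2-methylpropan-1-one
Product: 6 1-(4,6-dihydroxy-2-methoxy-3-methylphenyl)-2-methylpropan-1-one
Conditions: HCl (3 M aq.), MeOH, 50 °C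
Reagents that add atoms: none
Why: Acid-catalysed acetal cleavage (MOM removal) with methanol as the trap for the methoxymethyl cation; the aryl methyl ether and the hindered ketone should be inert to dilute HCl.

**Step 5**
Reactants: 6 1-(4,6-dihydroxy-2-methoxy-3-methylphenyl)-2-methylpropan-1-one; 7 N,N-dimethylmethyleneiminium iodide; 8 (+)-catechin
Product: 11 pilosanol B, via Mannich base 9 (not isolated), via ortho-quinone methide 10 (not isolated)
Conditions: 7 (1.0 equiv), NaOAc (1.1 equiv), MeCN, 0 °C to rt; then 8 (3 equiv), 1,4-dioxane, 75 °C, argon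
Reagents that add atoms: none
Why: Mannich aminomethylation of 6 at C5, its only free nuclear carbon, gives 9, whose acidic phenol/ammonium zwitterion loses dimethylamine on warming (E1cB) to the ortho-quinone methide 10; ring A of 8 then adds through C8 to the exocyclic methylene and both rings re-aromatise, which forms the CH2–C8 bond. The closest known reaction type is the ortho-quinone methide (Mannich base) route to methylene-bridged acylphloroglucinols and the ortho-hydroxybenzylation of flavan-3-ols. No ring is closed and no stereocentre is formed; C2 and C3 of 8 are carried through unchanged, and the acetate buffer keeps the medium weakly acidic so that base-induced epimerisation at C2 should not occur. Cross-coupling over homo-coupling is secured because 6 is fully converted into 9 before 8 is added and 8 cannot form a quinone methide of its own. The step also needs attack at C8 and not at C6 of ring A: no blocking group enforces this, and it rests on the inherent preference of free flavan-3-ols for C8 towards benzylic and quinone-methide electrophiles (the preference behind 4→8 interflavan bonds), so the C6 isomer is expected as the minor product to be removed by chromatography. An excess of 8 should suppress double alkylation at C6 and C8.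

**Compound list**
1 | 2,4,6-trihydroxytoluene | Cc1c(O)cc(O)cc1O | starting material
2 | isobutyryl chloride (2-methylpropanoyl chloride) | CC(C)C(Cl)=O | starting material
3 | 1-(2,4,6-trihydroxy-3-methylphenyl)-2-methylpropan-1-one | CC(C)C(=O)c1c(O)cc(O)c(C)c1O | intermediate
4 | 1-[2-hydroxy-4,6-bis(methoxymethoxy)-3-methylphenyl]-2-methylpropan-1-one | CC(C)C(=O)c1c(OCOC)cc(OCOC)c(C)c1O | intermediate
5 | 1-[2-methoxy-4,6-bis(methoxymethoxy)-3-methylphenyl]-2-methylpropan-1-one | CC(C)C(=O)c1c(OCOC)cc(OCOC)c(C)c1OC | intermediate
6 | 1-(4,6-dihydroxy-2-methoxy-3-methylphenyl)-2-methylpropan-1-one | CC(C)C(=O)c1c(O)cc(O)c(C)c1OC | intermediate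
7 | N,N-dimethylmethyleneiminium iodide | C=[N+](C)C.[I-] | starting material
8 | (+)-catechin, (2R,3S)-2-(3,4-dihydroxyphenyl)-3,4-dihydro-2H-chromene-3,5,7-triol | Oc1cc(O)c2c(c1)O[C@H](c1ccc(O)c(O)c1)[C@@H](O)C2 | starting material
9 | Mannich base, 1-{3-[(dimethylamino)methyl]-2,4-dihydroxy-6-methoxy-5-methylphenyl}-2-methylpropan-1-one | CC(C)C(=O)c1c(O)c(CN(C)C)c(O)c(C)c1OC | intermediate
10 | ortho-quinone methide, 5-hydroxy-3-methoxy-2-methyl-6-methylidene-4-(2-methylpropanoyl)cyclohexa-2,4-dien-1-one | C=C1C(=O)C(C)=C(OC)C(C(=O)C(C)C)=C1O | intermediate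
11 | pilosanol B, 1-[3-{[(2R,3S)-2-(3,4-dihydroxyphenyl)-3,5,7-trihydroxy-3,4-dihydro-2H-chromen-8-yl]methyl}-2,4-dihydroxy-6-methoxy-5-methylphenyl]-2-methylpropan-1-one | COc1c(C)c(O)c(Cc2c(O)cc(O)c3c2O[C@H](c2ccc(O)c(O)c2)[C@@H](O)C3)c(O)c1C(=O)C(C)C | target

**Step count.** Total: 5 steps. Longest linear sequence: 5 steps (1 → 3 → 4 → 5 → 6 → 11).

**Steps most likely to fail**

1. Step 5. Ring A of catechin may be attacked at C6 as well as at C8, and the product may be alkylated a second time, so that the wanted isomer has to be separated from close relatives. Fallback, setting out from 8 and 6 and coming back at 11, with the site fixed by a carbon–bromine bond: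
   - Catechin 8 would be benzylated on its four phenols (BnBr, K2CO3, DMF) to 5,7,3',4'-tetra-O-benzylcatechin F1.
   - Bromination with NBS (CH2Cl2, −78 °C), which on this ether is selective for C8, would give the 8-bromide F2.
   - Benzylation at O3 (NaH, BnBr, DMF) would give the penta-O-benzyl 8-bromide F3.
   - In parallel, 6 would be formylated at C5 by a Vilsmeier–Haack reaction (POCl3, DMF; then H2O) to the aldehyde F4, and both phenols benzylated (BnBr, K2CO3, DMF, 60 °C) to the dibenzyl ether aldehyde F5.
   - Bromine–lithium exchange on F3 (n-BuLi, THF, −78 °C) and addition of the aryllithium to the formyl group of F5, which is far more electrophilic than the hindered ketone, would give the diarylmethanol F6 as a mixture of carbinol epimers.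
   - Hydrogenolysis (H2, Pd(OH)2/C, THF–MeOH, trace AcOH) would remove the seven benzyl groups and the doubly benzylic hydroxyl and give 11.

2. Step 2. Etherification may take place at the 2-OH instead of the 6-OH, which would carry the wrong oxygen into the methylation of step 3. Fallback, setting out from 1 and coming back at 9, in which a formyl group decides the site:
   - 1 would be formylated (POCl3, DMF, EtOAc; then H2O) to 2,4,6-trihydroxy-3-methylbenzaldehyde F7.
   - The hydroxyl para to the formyl group, the only one not ortho to the carbonyl and the most acidic, would be methylated with one equivalent of MeI (K2CO3, DMF, rt) to 2,6-dihydroxy-4-methoxy-3-methylbenzaldehyde F8.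
   - Friedel–Crafts acylation of the single remaining nuclear position with 2 (TiCl4, CH2Cl2) would give the aldehyde F4 already met in the fallback above.
   - Reductive amination (Me2NH, NaBH(OAc)3, ClCH2CH2Cl, rt) would give the Mannich base 9, which would then be heated with 8 as in the second stage of step 5.

3. Step 4. The formaldehyde equivalents released from the two MOM groups may re-alkylate the free nuclear position of the product under acid and bridge two molecules through a methylene group. Fallback, setting out from 3 and coming back at 6, with no formaldehyde source: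
   - 3 would be benzylated twice (BnBr, K2CO3, acetone, reflux), with the same site preference as in step 2, to the 4,6-dibenzyl ether F9.
   - Methylation of the remaining hydroxyl (MeI, K2CO3, DMF, 50 °C) would give the methyl ether F10.
   - Hydrogenolysis (H2, Pd/C, EtOAc, rt) would give 6.

**Further compounds**
F1 | step 5 | (2R,3S)-5,7-bis(benzyloxy)-2-[3,4-bis(benzyloxy)phenyl]-3,4-dihydro-2H-chromen-3-ol | c1ccccc1COc1cc(OCc2ccccc2)c2c(c1)O[C@H](c1ccc(OCc3ccccc3)c(OCc3ccccc3)c1)[C@@H](O)C2
F2 | step 5 | (2R,3S)-5,7-bis(benzyloxy)-2-[3,4-bis(benzyloxy)phenyl]-8-bromo-3,4-dihydro-2H-chromen-3-ol | c1ccccc1COc1cc(OCc2ccccc2)c2c(c1Br)O[C@H](c1ccc(OCc3ccccc3)c(OCc3ccccc3)c1)[C@@H](O)C2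
F3 | step 5 | (2R,3S)-3,5,7-tris(benzyloxy)-2-[3,4-bis(benzyloxy)phenyl]-8-bromo-3,4-dihydro-2H-chromene | c1ccccc1COc1cc(OCc2ccccc2)c2c(c1Br)O[C@H](c1ccc(OCc3ccccc3)c(OCc3ccccc3)c1)[C@@H](OCc1ccccc1)C2
F4 | step 5 | 2,6-dihydroxy-4-methoxy-3-methyl-5-(2-methylpropanoyl)benzaldehyde | CC(C)C(=O)c1c(O)c(C=O)c(O)c(C)c1OC
F5 | step 5 | 2,6-bis(benzyloxy)-4-methoxy-3-methyl-5-(2-methylpropanoyl)benzaldehyde | CC(C)C(=O)c1c(OCc2ccccc2)c(C=O)c(OCc2ccccc2)c(C)c1OC
F6 | step 5 | 1-[2,4-bis(benzyloxy)-3-{hydroxy[(2R,3S)-3,5,7-tris(benzyloxy)-2-(3,4-bis(benzyloxy)phenyl)-3,4-dihydro-2H-chromen-8-yl]methyl}-6-methoxy-5-methylphenyl]-2-methylpropan-1-one (carbinol epimers) | CC(C)C(=O)c1c(OCc2ccccc2)c(C(O)c2c(OCc3ccccc3)cc(OCc3ccccc3)c3c2O[C@H](c2ccc(OCc4ccccc4)c(OCc4ccccc4)c2)[C@@H](OCc2ccccc2)C3)c(OCc2ccccc2)c(C)c1OC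
F7 | step 2 | 2,4,6-trihydroxy-3-methylbenzaldehyde | Cc1c(O)cc(O)c(C=O)c1O
F8 | step 2 | 2,6-dihydroxy-4-methoxy-3-methylbenzaldehyde | Cc1c(OC)cc(O)c(C=O)c1O
F9 | step 4 | 1-[4,6-bis(benzyloxy)-2-hydroxy-3-methylphenyl]-2-methylpropan-1-one | CC(C)C(=O)c1c(OCc2ccccc2)cc(OCc2ccccc2)c(C)c1O
F10 | step 4 | 1-[4,6-bis(benzyloxy)-2-methoxy-3-methylphenyl]-2-methylpropan-1-one | CC(C)C(=O)c1c(OCc2ccccc2)cc(OCc2ccccc2)c(C)c1OC
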